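**Retrosynthetic overview**
- The target comes from hydrogenolysis of two benzyl ethers, after the (4S)-carbinol has opened succinic anhydride. That carbinol comes from a methyl ketone by a ketoreductase.
- The keto-lactone comes from acid lactonisation of a δ-hydroxy N,N-diethylbenzamide. The benzene ring is bought and the δ-lactone is the only ring formed. The methyl ethers are exchanged for benzyl ethers at this stage.
- The 4-oxopentyl chain comes from a Wittig reaction (acetonylidene ylide) on a β-silyloxy aldehyde, then C=C hydrogenation.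
- The lactone stereocentre comes from Ru–(S)-BINAP (Noyori) hydrogenation of a 4-aryl-3-oxobutanoate, made by Masamune homologation of an arylacetic acid.
- The arylacetic acid comes from ortho-metalation/methylation, then lateral lithiation/carboxylation, of N,N-diethyl-2,5-dimethoxybenzamide.

Assumption: the SMILES is read as (3R) at the lactone carbon and (S) at the side-chain carbinol, and screening-kit ketoreductases count as available catalysts.

**Step 1**
Reactants: 1 2,5-dimethoxybenzoic acid; 2 diethylamine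
Product: 4 N,N-diethyl-2,5-dimethoxybenzamide, via 2,5-dimethoxybenzoyl chloride 3 (not isolated)
Conditions: (COCl)2, cat. DMF, CH2Cl2, 0 °C → rt; then Et2NH, Et3N, CH2Cl2, 0 °C → rt
Reagents that add atoms: diethylamine (2), CCNCC
Why: Amide formation through the acid chloride (nucleophilic acyl substitution) is near-quantitative for a simple benzoic acid and creates no stereocentre.

**Step 2**
Reactants: 4 N,N-diethyl-2,5-dimethoxybenzamide; 5 iodomethane
Product: 7 N,N-diethyl-3,6-dimethoxy-2-methylbenzamide, via ortho-aryllithium 6 (not isolated)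
Conditions: s-BuLi, TMEDA, THF, −78 °C; then MeI, −78 °C → rt
Reagents that add atoms: iodomethane (5), CI
Why: Directed ortho-metalation, in which the CONEt2 group and the 5-OMe group jointly direct lithiation to the carbon between them, followed by SN2 methylation of the aryllithium.

**Step 3**
Reactants: 7 N,N-diethyl-3,6-dimethoxy-2-methylbenzamide; 8 carbon dioxide
Product: 10 [2-(diethylcarbamoyl)-3,6-dimethoxyphenyl]acetic acid, via benzylic organolithium 9 (not isolated)
Conditions: LDA, THF, −78 °C; then CO2 (g), −78 → 0 °C; 1 M HCl work-up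
Reagents that add atoms: carbon dioxide (8), O=C=O
Why: Lateral (benzylic) lithiation of an o-toluamide gives an amide-stabilised benzylic anion that is carboxylated by CO2.

**Step 4**
Reactants: 10 [2-(diethylcarbamoyl)-3,6-dimethoxyphenyl]acetic acid; 11 potassium ethyl malonate
Product: 14 ethyl 4-[2-(diethylcarbamoyl)-3,6-dimethoxyphenyl]-3-oxobutanoate, via acyl imidazolide 12 (not isolated), via acylmalonic half-ester 13 (not isolated)
Conditions: CDI, THF, rt; then KO2CCH2CO2Et, MgCl2, Et3N, MeCN/THF, rt → 45 °C; 1 M HCl work-up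
Reagents that add atoms: potassium ethyl malonate (11), CCOC(=O)CC(=O)[O-].[K+]
Why: Masamune homologation, in which the acyl imidazolide is C-acylated by the magnesium malonate enolate and the adduct decarboxylates on acidification, under conditions too mild to touch the hindered amide.

**Step 5**
Reactants: 14 ethyl 4-[2-(diethylcarbamoyl)-3,6-dimethoxyphenyl]-3-oxobutanoate
Product: 15 ethyl (3S)-4-[2-(diethylcarbamoyl)-3,6-dimethoxyphenyl]-3-hydroxybutanoate
Conditions: RuCl2[(S)-BINAP] (1 mol %), H2 (10 bar), EtOH, 60 °C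
Reagents that add atoms: none
Why: Noyori asymmetric hydrogenation of a chelating β-keto ester, where (S)-BINAP gives the (S)-β-hydroxy ester (as acetoacetate gives (S)-3-hydroxybutanoate), sets the first stereocentre, the future lactone carbon.

**Step 6**
Reactants: 15 ethyl (3S)-4-[2-(diethylcarbamoyl)-3,6-dimethoxyphenyl]-3-hydroxybutanoate; 16 tert-butyldimethylsilyl chloride
Product: 17 ethyl (3S)-3-[(tert-butyldimethylsilyl)oxy]-4-[2-(diethylcarbamoyl)-3,6-dimethoxyphenyl]butanoate
Conditions: TBSCl, imidazole, DMF, rt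
Reagents that add atoms: tert-butyldimethylsilyl chloride (16), CC(C)(C)[Si](C)(C)Cl
Why: Standard O-silylation masks the carbinol against elimination and premature lactonisation during chain extension and leaves the stereocentre untouched.

**Step 7**
Reactants: 17 ethyl (3S)-3-[(tert-butyldimethylsilyl)oxy]-4-[2-(diethylcarbamoyl)-3,6-dimethoxyphenyl]butanoate
Product: 18 2-[(2S)-2-[(tert-butyldimethylsilyl)oxy]-4-oxobutyl]-N,N-diethyl-3,6-dimethoxybenzamide
Conditions: DIBAL-H (1.1 equiv), CH2Cl2, −78 °C; then MeOH, aq. Rochelle salt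
Reagents that add atoms: none
Why: Partial ester reduction by DIBAL-H at −78 °C stops at the aluminium hemiacetal, which gives the aldehyde on work-up, while the twisted, doubly ortho-substituted diethylamide is inert.

**Step 8**
Reactants: 18 2-[(2S)-2-[(tert-butyldimethylsilyl)oxy]-4-oxobutyl]-N,N-diethyl-3,6-dimethoxybenzamide; 19 1-(triphenylphosphoranylidene)propan-2-one
Product: 20 2-[(2R,4E)-2-[(tert-butyldimethylsilyl)oxy]-6-oxohept-4-en-1-yl]-N,N-diethyl-3,6-dimethoxybenzamide
Conditions: Ph3P=CHC(O)CH3, toluene, 80 °C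
Reagents that add atoms: 1-(triphenylphosphoranylidene)propan-2-one (19), CC(=O)C=P(c1ccccc1)(c1ccccc1)c1ccccc1
Why: Wittig olefination with a stabilised, non-basic ylide gives the E-enone without β-elimination of the silyloxy group; the stereocentre is untouched and its descriptor changes from S to R only through CIP priorities.

**Step 9**
Reactants: 20 2-[(2R,4E)-2-[(tert-butyldimethylsilyl)oxy]-6-oxohept-4-en-1-yl]-N,N-diethyl-3,6-dimethoxybenzamide
Product: 21 2-[(2R)-2-[(tert-butyldimethylsilyl)oxy]-6-oxoheptyl]-N,N-diethyl-3,6-dimethoxybenzamide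
Conditions: H2 (1 atm), 10% Pd/C, EtOAc, rt
Reagents that add atoms: none
Why: Heterogeneous catalytic hydrogenation saturates the conjugated C=C while the ketone, silyl ether, amide and aryl ethers are inert in EtOAc.

**Step 10**
Reactants: 21 2-[(2R)-2-[(tert-butyldimethylsilyl)oxy]-6-oxoheptyl]-N,N-diethyl-3,6-dimethoxybenzamide
Product: 23 (3R)-5,8-dimethoxy-3-(4-oxopentyl)-3,4-dihydro-1H-isochromen-1-one, via desilylated hydroxy amide 22 (not isolated)
Conditions: 3 M aq. HCl/1,4-dioxane (1:1), 90 °C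
Reagents that add atoms: none
Why: Acidic desilylation followed by intramolecular acyl substitution (lactonisation of a δ-hydroxy benzamide) keeps the carbinol C–O bond intact, so configuration is retained, and the aqueous medium keeps hemiketal formation with the ketone reversible so material funnels to the lactone.

**Step 11**
Reactants: 23 (3R)-5,8-dimethoxy-3-(4-oxopentyl)-3,4-dihydro-1H-isochromen-1-one
Product: 24 (3R)-5,8-dihydroxy-3-(4-oxopentyl)-3,4-dihydro-1H-isochromen-1-one
Conditions: BBr3, CH2Cl2, −78 → 0 °C; then H2O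
Reagents that add atoms: none
Why: Lewis-acid cleavage of aryl methyl ethers by BBr3 is done here, where only a robust aryl lactone and a ketone are present.

**Step 12**
Reactants: 24 (3R)-5,8-dihydroxy-3-(4-oxopentyl)-3,4-dihydro-1H-isochromen-1-one; 25 benzyl bromide
Product: 26 (3R)-5,8-bis(benzyloxy)-3-(4-oxopentyl)-3,4-dihydro-1H-isochromen-1-one
Conditions: BnBr, K2CO3, cat. TBAI, DMF, 60 °C (Ar)
Reagents that add atoms: benzyl bromide (25), BrCc1ccccc1
Why: Williamson etherification of both phenoxides installs groups that are removed at the end under neutral hydrogenolysis, so the final ester and acid never meet a Lewis acid.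

**Step 13**
Reactants: 26 (3R)-5,8-bis(benzyloxy)-3-(4-oxopentyl)-3,4-dihydro-1H-isochromen-1-one
Product: 27 (3R)-5,8-bis(benzyloxy)-3-[(4S)-4-hydroxypentyl]-3,4-dihydro-1H-isochromen-1-one
Conditions: (S)-selective ketoreductase (NAD(P)H-dependent alcohol dehydrogenase), NADP+ (cat.), iPrOH, phosphate buffer pH 7/DMSO (9:1), 30 °C
Reagents that add atoms: none
Why: A Prelog-selective ketoreductase delivers hydride to the re face of the methyl ketone (small group methyl, large group the chain) to give the (S)-carbinol under catalyst control, independent of the remote lactone centre, with isopropanol recycling the cofactor.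

**Step 14**
Reactants: 27 (3R)-5,8-bis(benzyloxy)-3-[(4S)-4-hydroxypentyl]-3,4-dihydro-1H-isochromen-1-one; 28 succinic anhydride
Product: 29 4-{[(2S)-5-[(3R)-5,8-bis(benzyloxy)-1-oxo-3,4-dihydro-1H-isochromen-3-yl]pentan-2-yl]oxy}-4-oxobutanoic acid
Conditions: succinic anhydride, DMAP, Et3N, CH2Cl2, rt; 1 M HCl work-up
Reagents that add atoms: succinic anhydride (28), O=C1CCC(=O)O1
Why: DMAP-catalysed ring-opening acylation of the only free hydroxyl gives the half-ester directly, with retention because the carbinol C–O bond is not broken.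

**Step 15**
Reactants: 29 4-{[(2S)-5-[(3R)-5,8-bis(benzyloxy)-1-oxo-3,4-dihydro-1H-isochromen-3-yl]pentan-2-yl]oxy}-4-oxobutanoic acid
Product: 30 aspergimarin B
Conditions: H2 (1 atm), 10% Pd/C, EtOAc/THF, rt
Reagents that add atoms: none
Why: Hydrogenolysis of the two benzyl aryl ethers is neutral and leaves the lactone (a homobenzylic, not benzylic, C–O), the alkyl ester, the acid and both stereocentres untouched.

**Compound list**
1 | 2,5-dimethoxybenzoic acid | COc1ccc(OC)c(C(=O)O)c1 | starting material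
2 | diethylamine | CCNCC | starting material
3 | 2,5-dimethoxybenzoyl chloride (formed in situ) | COc1ccc(OC)c(C(=O)Cl)c1 | intermediate
4 | N,N-diethyl-2,5-dimethoxybenzamide | CCN(CC)C(=O)c1cc(OC)ccc1OC | intermediate
5 | iodomethane | CI | starting material
6 | ortho-aryllithium: N,N-diethyl-2-lithio-3,6-dimethoxybenzamide (formed in situ) | CCN(CC)C(=O)c1c([Li])c(OC)ccc1OC | intermediate
7 | N,N-diethyl-3,6-dimethoxy-2-methylbenzamide | CCN(CC)C(=O)c1c(C)c(OC)ccc1OC | intermediate
8 | carbon dioxide | O=C=O | starting material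
9 | benzylic organolithium: N,N-diethyl-2-(lithiomethyl)-3,6-dimethoxybenzamide (formed in situ) | CCN(CC)C(=O)c1c(C[Li])c(OC)ccc1OC | intermediate
10 | [2-(diethylcarbamoyl)-3,6-dimethoxyphenyl]acetic acid | CCN(CC)C(=O)c1c(CC(=O)O)c(OC)ccc1OC | intermediate
11 | potassium ethyl malonate (potassium 3-ethoxy-3-oxopropanoate) | CCOC(=O)CC(=O)[O-].[K+] | starting material
12 | acyl imidazolide: N,N-diethyl-2-[2-(1H-imidazol-1-yl)-2-oxoethyl]-3,6-dimethoxybenzamide (formed in situ) | CCN(CC)C(=O)c1c(CC(=O)n2ccnc2)c(OC)ccc1OC | intermediate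
13 | acylmalonic half-ester: 4-[2-(diethylcarbamoyl)-3,6-dimethoxyphenyl]-2-(ethoxycarbonyl)-3-oxobutanoic acid (magnesium chelate in the flask) | CCOC(=O)C(C(=O)O)C(=O)Cc1c(OC)ccc(OC)c1C(=O)N(CC)CC | intermediate
14 | ethyl 4-[2-(diethylcarbamoyl)-3,6-dimethoxyphenyl]-3-oxobutanoate | CCOC(=O)CC(=O)Cc1c(OC)ccc(OC)c1C(=O)N(CC)CC | intermediate
15 | ethyl (3S)-4-[2-(diethylcarbamoyl)-3,6-dimethoxyphenyl]-3-hydroxybutanoate | CCOC(=O)C[C@@H](O)Cc1c(OC)ccc(OC)c1C(=O)N(CC)CC | intermediate
16 | tert-butyldimethylsilyl chloride | CC(C)(C)[Si](C)(C)Cl | starting material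
17 | ethyl (3S)-3-[(tert-butyldimethylsilyl)oxy]-4-[2-(diethylcarbamoyl)-3,6-dimethoxyphenyl]butanoate | CCOC(=O)C[C@@H](O[Si](C)(C)C(C)(C)C)Cc1c(OC)ccc(OC)c1C(=O)N(CC)CC | intermediate
18 | 2-[(2S)-2-[(tert-butyldimethylsilyl)oxy]-4-oxobutyl]-N,N-diethyl-3,6-dimethoxybenzamide | O=CC[C@@H](O[Si](C)(C)C(C)(C)C)Cc1c(OC)ccc(OC)c1C(=O)N(CC)CC | intermediate
19 | 1-(triphenylphosphoranylidene)propan-2-one (acetonylidenetriphenylphosphorane) | CC(=O)C=P(c1ccccc1)(c1ccccc1)c1ccccc1 | starting material
20 | 2-[(2R,4E)-2-[(tert-butyldimethylsilyl)oxy]-6-oxohept-4-en-1-yl]-N,N-diethyl-3,6-dimethoxybenzamide | CC(=O)/C=C/C[C@@H](O[Si](C)(C)C(C)(C)C)Cc1c(OC)ccc(OC)c1C(=O)N(CC)CC | intermediate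
21 | 2-[(2R)-2-[(tert-butyldimethylsilyl)oxy]-6-oxoheptyl]-N,N-diethyl-3,6-dimethoxybenzamide | CC(=O)CCC[C@@H](O[Si](C)(C)C(C)(C)C)Cc1c(OC)ccc(OC)c1C(=O)N(CC)CC | intermediate
22 | desilylated hydroxy amide: N,N-diethyl-2-[(2R)-2-hydroxy-6-oxoheptyl]-3,6-dimethoxybenzamide (formed in situ) | CC(=O)CCC[C@@H](O)Cc1c(OC)ccc(OC)c1C(=O)N(CC)CC | intermediate
23 | (3R)-5,8-dimethoxy-3-(4-oxopentyl)-3,4-dihydro-1H-isochromen-1-one | CC(=O)CCC[C@@H]1Cc2c(OC)ccc(OC)c2C(=O)O1 | intermediate
24 | (3R)-5,8-dihydroxy-3-(4-oxopentyl)-3,4-dihydro-1H-isochromen-1-one | CC(=O)CCC[C@@H]1Cc2c(O)ccc(O)c2C(=O)O1 | intermediate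
25 | benzyl bromide | BrCc1ccccc1 | starting material
26 | (3R)-5,8-bis(benzyloxy)-3-(4-oxopentyl)-3,4-dihydro-1H-isochromen-1-one | CC(=O)CCC[C@@H]1Cc2c(OCc3ccccc3)ccc(OCc3ccccc3)c2C(=O)O1 | intermediate
27 | (3R)-5,8-bis(benzyloxy)-3-[(4S)-4-hydroxypentyl]-3,4-dihydro-1H-isochromen-1-one | C[C@H](O)CCC[C@@H]1Cc2c(OCc3ccccc3)ccc(OCc3ccccc3)c2C(=O)O1 | intermediate
28 | succinic anhydride | O=C1CCC(=O)O1 | starting material
29 | 4-{[(2S)-5-[(3R)-5,8-bis(benzyloxy)-1-oxo-3,4-dihydro-1H-isochromen-3-yl]pentan-2-yl]oxy}-4-oxobutanoic acid | C[C@@H](CCC[C@@H]1Cc2c(OCc3ccccc3)ccc(OCc3ccccc3)c2C(=O)O1)OC(=O)CCC(=O)O | intermediate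
30 | aspergimarin B: 4-{[(2S)-5-[(3R)-5,8-dihydroxy-1-oxo-3,4-dihydro-1H-isochromen-3-yl]pentan-2-yl]oxy}-4-oxobutanoic acid | C[C@@H](CCC[C@@H]1Cc2c(O)ccc(O)c2C(=O)O1)OC(=O)CCC(=O)O | target

**Totals**
Total step count: 15. Longest linear sequence: 15 steps (1 to 30).

**Three steps most likely to fail**

Step 10 (desilylation/lactonisation). The hindered amide closes slowly, and the freed carbinol can form a cyclic hemiketal or enol ether with the side-chain ketone. The fallback sets out from 21 and comes back at 23. NaBH4 in MeOH at 0 °C reduces the ketone of 21 to the epimeric carbinols 2-[(2R)-2-[(tert-butyldimethylsilyl)oxy]-6-hydroxyheptyl]-N,N-diethyl-3,6-dimethoxybenzamide F1. TsOH·H2O in toluene at reflux then removes the silyl group and closes the lactone with no ketone in the molecule, giving (3R)-3-(4-hydroxypentyl)-5,8-dimethoxy-3,4-dihydro-1H-isochromen-1-one F2 as a mixture of side-chain epimers. Dess–Martin periodinane in CH2Cl2 oxidises the side-chain carbinol back to the methyl ketone 23.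

Step 13 (enzymatic reduction). The lipophilic bis-benzyl substrate may be accepted poorly by the ketoreductases screened. The fallback sets out from 26 and comes back at 27. NaBH4 in MeOH/THF at 0 °C gives (3R)-5,8-bis(benzyloxy)-3-(4-hydroxypentyl)-3,4-dihydro-1H-isochromen-1-one F3 as a 1:1 mixture at the carbinol. A lipase (serine hydrolase, immobilised Candida antarctica lipase B) with vinyl acetate in MTBE at 35 °C acetylates only the (4R)-epimer (Kazlauskas rule) to (2R)-5-[(3R)-5,8-bis(benzyloxy)-1-oxo-3,4-dihydro-1H-isochromen-3-yl]pentan-2-yl acetate F4. The unreacted (4S)-alcohol, separated by chromatography, is 27 (at most 50%).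

Step 5 (asymmetric hydrogenation). The neighbouring amide may bind ruthenium and lower rate or ee. The fallback sets out from 10 and comes back at 20. BH3·SMe2 in THF reduces the acid to N,N-diethyl-2-(2-hydroxyethyl)-3,6-dimethoxybenzamide F5. Iridium-catalysed transfer-hydrogenative (Krische) allylation from the alcohol oxidation level gives N,N-diethyl-2-[(2R)-2-hydroxypent-4-en-1-yl]-3,6-dimethoxybenzamide F6. Its conditions are allyl acetate, [Ir(cod)Cl]2, a BINAP-type ligand, 4-chloro-3-nitrobenzoic acid, Cs2CO3, THF, 100 °C. The ligand enantiomer is chosen, and checked by Mosher ester analysis, to give the (R)-carbinol. TBSCl/imidazole gives 2-[(2R)-2-[(tert-butyldimethylsilyl)oxy]pent-4-en-1-yl]-N,N-diethyl-3,6-dimethoxybenzamide F7. Cross-metathesis with methyl vinyl ketone (Hoveyda–Grubbs II, CH2Cl2, 40 °C) gives the E-enone 20.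

**Further compounds**
F1 | step 10 | 2-[(2R)-2-[(tert-butyldimethylsilyl)oxy]-6-hydroxyheptyl]-N,N-diethyl-3,6-dimethoxybenzamide (epimers at C6) | CC(O)CCC[C@@H](O[Si](C)(C)C(C)(C)C)Cc1c(OC)ccc(OC)c1C(=O)N(CC)CC
F2 | step 10 | (3R)-3-(4-hydroxypentyl)-5,8-dimethoxy-3,4-dihydro-1H-isochromen-1-one (epimers at the side-chain carbinol) | CC(O)CCC[C@@H]1Cc2c(OC)ccc(OC)c2C(=O)O1
F3 | step 13 | (3R)-5,8-bis(benzyloxy)-3-(4-hydroxypentyl)-3,4-dihydro-1H-isochromen-1-one (epimers at the side-chain carbinol) | CC(O)CCC[C@@H]1Cc2c(OCc3ccccc3)ccc(OCc3ccccc3)c2C(=O)O1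
F4 | step 13 | (2R)-5-[(3R)-5,8-bis(benzyloxy)-1-oxo-3,4-dihydro-1H-isochromen-3-yl]pentan-2-yl acetate | C[C@H](CCC[C@@H]1Cc2c(OCc3ccccc3)ccc(OCc3ccccc3)c2C(=O)O1)OC(C)=O
F5 | step 5 | N,N-diethyl-2-(2-hydroxyethyl)-3,6-dimethoxybenzamide | CCN(CC)C(=O)c1c(CCO)c(OC)ccc1OC
F6 | step 5 | N,N-diethyl-2-[(2R)-2-hydroxypent-4-en-1-yl]-3,6-dimethoxybenzamide | C=CC[C@@H](O)Cc1c(OC)ccc(OC)c1C(=O)N(CC)CC
F7 | step 5 | 2-[(2R)-2-[(tert-butyldimethylsilyl)oxy]pent-4-en-1-yl]-N,N-diethyl-3,6-dimethoxybenzamide | C=CC[C@@H](O[Si](C)(C)C(C)(C)C)Cc1c(OC)ccc(OC)c1C(=O)N(CC)CC
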